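The run lasts 10 min, and the initiator's half-life of 40.8 s is far shorter, so this flask receives its radicals early.

substrate 2.0 M; reagent 2.00 M; initiator 84 mM; time 10 min

    substrate + initiating radical → capped initiator + first chain carrier (k1 = 51000 M⁻¹ s⁻¹)
    first chain carrier → ended carrier (k2 = 120 s⁻¹)
    initiator → 2 initiating radical (k3 = 0.017 s⁻¹)
    substrate + second chain carrier → by-product + first chain carrier (k4 = 13000 M⁻¹ s⁻¹)
    crystals ⇌ by-product, rate k5*(cs5 - [by-product]) while solid is left; crystals form when [by-product] > cs5 (cs5 = 0.67 M, k5 = 2.2 s⁻¹)
    reagent + first chain carrier → product + second chain carrier (k6 = 5900 M⁻¹ s⁻¹)
    2 first chain carrier → ended chains (k7 = 8 × 10⁶ M⁻¹ s⁻¹)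

- a species is counted by the substrate in it: one ended chains counts as two
- amounts and yields of by-product count crystals too
- a step written with two of one species runs at k times the square of its concentration and takes two of it each time
- given per volume of solution although it is solid: crystals
- run time (flask): 10 min

1. product at 10 min, in percent of the substrate charged
2. the change that raises the amount of product at 10 min, in percent of the substrate charged most ("none" if none brings more than 2 percentage points) (blue / green / grey / none)
3. amount of product at 10 min, in percent of the substrate charged, after blue

- blue: doubling the amount of reagent, all else as stated
- green: doubling the dissolution coefficient of step 5, all else as stated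
- grey: doubling the solubility in step 5, all else as stated

Follow one substrate molecule. Whichever radical takes it, it becomes a first chain carrier and stands at a fork: reagent turns it into product, or it ends, by itself or with a partner.

Two views of that fork compete, and I reckon both. Radicals made at the start, balanced against both endings, hold the first chain carrier near 1.01 × 10⁻⁵ M, so each carrier ends at 282 s⁻¹. From this comes the even-odds level 0.0478 M: the reagent concentration at which a first chain carrier is as likely to end as to make product.

The fixed-odds view sets the charge of 2.00 M against that level, and expects 97.7 %.

The sliding-odds view objects that substrate and reagent are charged equally, so reagent falls as the run proceeds and the odds worsen. Summed along the run, with carrier held at its starting value: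

amount left = even-odds level × ln(reagent charged / amount left)

Three rounds of substitution give 0.136 M of reagent unused, hence 93.2 %. Each lost substrate costs one radical, and that loss stays below the 0.168 M of radicals available, so the chain outlasts the substrate.

Doubled reagent ends near 2.00 M, which gives 98.3 %. By-product feeds no step at the fork, so the choice is blue.

The forecast takes the sliding side's choice with 94.3 %, blue and 98.6 %, but on its own grounds: the loss is “the substrate capped by initiating radicals up to that moment”. My number for the flask lies lower.

The flask gives 94.2 %; blue gains 4.2 percentage points and reaches 98.4 %.

Fixed odds lose here by 3.5 points; under blue they give 98.8 %, still above the flask's value, by 0.37 points. In the flask at 0.189 min, the reagent step took first chain carrier 52 times as fast as the step to ended carrier, and the reagent left at 10.0 min, 0.115 M, is 2.41 times the even-odds level.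

With 0.021 M of initiator, the level in the neighbour flask is 0.0309 M, and the budget of 0.0420 M of radicals caps the sum, giving 74.3 %. The run of the neighbour flask gives 80.3 %, with 18 % of substrate left and 0 % of initiator.

The numbers of this flask are assumed; the flask was simulated.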